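Assumption: the biaryl axis C5'–C6'' carries three ortho oxygen substituents and is treated as freely rotating, in line with the target structure, which defines no axial configuration.

## Structural features

The target is built from two C15 flavonoid units: a (2S)-flavanone of the eriodictyol type (unit 1; chromanone atoms O1 to C8a, ring B C1' to C6') and a flavone of the luteolin type (unit 2; chromone atoms O1'' to C8a'', ring B C1''' to C6'''). The units are joined by one biaryl bond between C5' of the catechol ring B of unit 1, ortho to the 4'-hydroxyl, and C6'' of the phloroglucinol ring A of unit 2, between the 5''- and 7''-hydroxyls. There is a single stereocentre, C2 of unit 1 (S), with no neighbouring stereocentre. The flavanone is the fragile part: base opens the C2–O1 bond by retro-oxa-Michael reaction to the chalcone, acid can ionise the same bond with help from the para 4'-oxygen, either way with loss of configuration, and the eight free phenols (two catechols) are sensitive to oxidation. The real difficulty is the inter-flavonoid bond: it links two electron-rich rings, it must sit at C6'' and not at C8'' (positions of ring A that differ only in which ortho oxygen is the ring oxygen O1''), and it must sit at C5' of a catechol ring, a position that quinone-type chemistry on that ring does not address. The feature that the key step exploits is that ring A of unit 2 is a folded triketide: C5'', C7'' and C8a'' carry oxygen and alternate with C4a'', C6'' and C8'', so C6'' with its aryl group can be the alpha carbon of an arylacetic ester (C6''–C7''), C5'' an acyl carbon, and C8''–C8a''–O1'' the 2-methyl group and ring oxygen of a 4-pyranone that already contains ring C. Closing ring A onto that pyranone therefore makes the biaryl connection without any aryl–aryl coupling and fixes C6'' against C8'' by connectivity.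

## Logic of the disconnections

24 to 23: the seven benzyl–oxygen bonds are cut. The free polyphenol with its labile flavanone should appear only in the last step, and benzyl ethers can be removed under neutral, non-ionising conditions. The gain is that every earlier intermediate carries at most one free phenol. The forward step must stop before the C2''=C3'' double bond, the C4 ketone or the benzylic C2–O1 bond is reduced.

23 to 20 and 22: the bond C2–C1' is cut. It is the one bond at the stereocentre that separates a nucleophilic aryl group from a planar, prochiral acceptor, so unit 1 is completed and C2 is set in the same event. The gain is large: 23 falls into a biaryl flavone and a simple chromone, and the flavanone exists for only one step before deprotection. The forward step must deliver the aryl group to the Re face of C2 of 22 under conditions mild enough that the product does not reopen, and it must leave the beta,beta-disubstituted enone of unit 2 untouched.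

20 to 19 to 18: the C1'–B bond is exchanged for C1'–Br, then the benzyl ether at O7'' is cut. A bromide is the handle that survives the strongly basic ring construction; O7'' is capped because it is the acidic phenol, while the chelated 5''-hydroxyl can stay free. The gain is modest, but it separates the key step from the late-stage chemistry. The forward steps must benzylate O7'' and not O5'', and borylate an unhindered aryl bromide next to a free phenol.

18 to 10 and 15 (through 16 and 17): the bonds C5''–C6'' and C7''–C8'' of ring A of unit 2 are cut. This is the strategic cut, and in one sentence it reads: ring A of unit 2 is closed by a Claisen/Dieckmann annulation of 16 with 15. The aryl–aryl bond C5'–C6'' is not broken at all; it is traced back to the aryl–CH2 bond of 15, and ring A is taken apart around it. C5'' becomes the carboxyl carbon of 10, C6''–C7'' the acetate unit of 15, C8'' the 2-methyl group of 10, and O1''–C8a'' stays inside the pyranone of 10. The gain is that the hardest bond and the C6''/C8'' question disappear together, and 18 falls into two fragments of similar size with unambiguous substitution. The forward step must acylate the enolate of 15 on carbon and then close ring A through the lateral carbanion without opening the pyranone, because a ring-opened triketide would pass through a symmetrical acylphloroglucinol and lose the regiochemical information.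

10 to 9 to 6 and 3: the ester C–O bond is cut, then the pyranone bonds C3–C4 and O1–C2 (with 7 and 8 as transient species). The C4–C5–C6(aryl) part is an aroylketene and the C2(methyl)–C3(carboxyl) part an acetoacetate enamine, each one step from commercial material. The gain is a two-component assembly of the fully substituted heterocycle with the carboxyl group already at C3. The forward step needs C-acylation of the enamine, ring closure with loss of the amine, and an ester that can later be removed without base.

6 to 4 and 5; 3 to 1 and 2: the acyl–carbon bond of 6 and the C–N bond of 3 are cut. Both are standard condensations of commercial compounds. The demand is only that 6 forms by C-acylation and that 3 is made below the temperature at which 1 fragments.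

15 to 14 to 13 to 12 to 11: the bond between the ester carbon and the benzylic carbon of 15 is cut, so the benzylic carbon (the future C6'') is the formyl carbon of 13; 13 is then traced to 11 by exchange of the oxygen protecting groups. 11 already has the complete pattern of ring B of unit 1: the formyl carbon on the future C5', oxygens on C4' and C3', and bromine para to the free phenol on C1'. The gain is that no regiochemical decision on ring B remains. The forward steps must homologate a hindered ortho-alkoxy benzaldehyde without touching the aryl bromide.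

22 to 21: the two benzyl ether bonds are cut. 21 is commercial, and the same protecting group as elsewhere allows one final deprotection. The forward step must also alkylate the chelated 5-hydroxyl.

## Other disconnections considered

Alternative 1: cut the biaryl bond C5'–C6'' and join the rings by Suzuki–Miyaura coupling; this is the route that comes to mind first. 7,3',4'-Tri-O-benzylluteolin A1 would be iodinated to the 6''-iodide A2 and coupled with the ring B boronate A3 (from 5-bromovanillin) to give the biaryl aldehyde A4, which would be carried to the flavanone through a chalcone. Grounds for preferring the chosen plan: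
- C6'' versus C8'' would be decided by the halogenation of A1, which rests on the free 5''-hydroxyl and the protecting pattern, not on connectivity.
- The coupling would join a di-ortho-oxygenated, electron-rich iodide to an ortho-alkoxy boronate, the situation in which oxidative addition is slow and protodeboronation and dehalogenation compete.
- The aldehyde handle of A4 leads to the flavanone through a chalcone, whose enantioselective cyclisation is less dependable than the conjugate addition open to the chosen plan.
- The step count would be similar, so nothing is gained in return.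

Alternative 2: cut the same bond but close it intramolecularly across a temporary one-atom bridge between O4' and O5''. The 5''-oxygen of A1 and the 4'-oxygen of a 5-bromo-3,4-dioxygenated benzaldehyde would be joined as the mixed methylene acetal A5, a Pd-catalysed direct arylation would close the seven-membered dibenzodioxepine A6, and acid would remove the bridge. The idea is sound in principle, because O5'' has C6'' as its only free ortho position and O4' has only C5'. Grounds for preferring the chosen plan:
- The hydrogen-bonded 5''-hydroxyl is the least reactive oxygen for building the bridge.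
- Closure of a seven-membered ring by direct arylation is slower than the six-membered closure that makes the lactone version of this idea reliable.
- Installing the bridge, removing it and reprotecting would add about four steps and give no handle for the stereocentre.

Alternative 3: cut the same bond in the sense of the presumed biosynthesis, an oxidative coupling of two phenols. The catechol A7, (2S)-5,7-di-O-benzyleriodictyol, would be oxidised to the o-quinone A8 and attacked by ring A of A1. Grounds for preferring the chosen plan:
- Carbon nucleophiles are expected to add to a 4-substituted o-quinone para to a carbonyl oxygen, which here is C6' or C2' and not C5'.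
- Ring A of A1 can react at C8'' as well as at C6''.
- A8 can tautomerise to a quinone methide through C2–H, which would destroy the stereocentre.
- Two regiochemical questions and the configuration would thus rest on substrate bias alone.

Key step: step 9

## Route

Step 1
Reactants: 1 tert-butyl acetoacetate; 2 pyrrolidine
Product: 3 tert-butyl (2E)-3-(pyrrolidin-1-yl)but-2-enoate
Conditions: pyrrolidine (1.1 equiv), 4 Å molecular sieves, CH2Cl2, 25 °C
Reagents that add atoms: none
Why: Condensation of a secondary amine with the ketone of a beta-keto ester gives the conjugated enamine (vinylogous carbamate); room temperature avoids thermal loss of acetylketene from 1.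

Step 2
Reactants: 4 3,4-bis(benzyloxy)benzoic acid; 5 Meldrum's acid (2,2-dimethyl-1,3-dioxane-4,6-dione)
Product: 6 5-{[3,4-bis(benzyloxy)phenyl](hydroxy)methylidene}-2,2-dimethyl-1,3-dioxane-4,6-dione
Conditions: DCC (1.1 equiv), DMAP (1.5 equiv), CH2Cl2, 0 °C to 25 °C; dilute HCl wash
Reagents that add atoms: none
Why: Carbodiimide/DMAP C-acylation of Meldrum's acid; the product is the stable enol and is freed from DMAP by the acid wash.

Step 3
Reactants: 6 5-{[3,4-bis(benzyloxy)phenyl](hydroxy)methylidene}-2,2-dimethyl-1,3-dioxane-4,6-dione; 3 tert-butyl (2E)-3-(pyrrolidin-1-yl)but-2-enoate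
Product: 9 tert-butyl 6-[3,4-bis(benzyloxy)phenyl]-2-methyl-4-oxo-4H-pyran-3-carboxylate, via aroylketene 7 (not isolated), via acylated enamine 8 (not isolated)
Conditions: slow addition of 6 to 3 (1.2 equiv), toluene, 95 °C; then TsOH·H2O (1.2 equiv), 25 °C
Reagents that add atoms: none
Why: Thermolysis of the acyl Meldrum's acid releases acetone and CO2 to give aroylketene 7, whose ketene carbon is attacked by the nucleophilic alpha carbon of enamine 3 (C-acylation, formal [4+2] cycloaddition); acid then lets the aroyl enol oxygen add to the enamine carbon of 8 and expel pyrrolidine to give the 4-pyranone. Only one pyranone can form, because the tert-butyl ester does not lactonise.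

Step 4
Reactants: 9 tert-butyl 6-[3,4-bis(benzyloxy)phenyl]-2-methyl-4-oxo-4H-pyran-3-carboxylate
Product: 10 6-[3,4-bis(benzyloxy)phenyl]-2-methyl-4-oxo-4H-pyran-3-carboxylic acid
Conditions: CF3CO2H/CH2Cl2 (1:4), 0 °C to 25 °C
Reagents that add atoms: none
Why: Acidolysis of the tert-butyl ester (E1 loss of isobutene) frees the acid without base, which would open the pyranone; aryl benzyl ethers should be stable to CF3CO2H at this temperature.

Step 5
Reactants: 11 5-bromo-2-hydroxy-3-methoxybenzaldehyde
Product: 12 5-bromo-2,3-dihydroxybenzaldehyde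
Conditions: BBr3 (2 equiv), CH2Cl2, −78 °C to 25 °C; H2O
Reagents that add atoms: none
Why: Lewis-acid cleavage of the aryl methyl ether (borane–ether complex, then SN2 attack of bromide on the methyl group); the aldehyde and the aryl bromide are inert under these conditions.

Step 6
Reactants: 12 5-bromo-2,3-dihydroxybenzaldehyde
Product: 13 2,3-bis(benzyloxy)-5-bromobenzaldehyde
Conditions: BnBr (2.4 equiv), K2CO3 (3 equiv), DMF, 60 °C
Reagents that add atoms: benzyl bromide, BrCc1ccccc1
Why: Williamson ether synthesis on both phenols; the chelated 2-hydroxyl reacts at 60 °C in DMF.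

Step 7
Reactants: 13 2,3-bis(benzyloxy)-5-bromobenzaldehyde
Product: 14 1,2-bis(benzyloxy)-5-bromo-3-[2-(methanesulfinyl)-2-(methylsulfanyl)ethenyl]benzene
Conditions: CH3S(O)CH2SCH3 (1.3 equiv), benzyltrimethylammonium hydroxide (40% in MeOH, cat.), THF, reflux
Reagents that add atoms: methyl (methylsulfanyl)methyl sulfoxide, CS(=O)CSC
Why: Base-catalysed Knoevenagel-type condensation of the acidic methylene of the dithioacetal S-oxide with the aldehyde, then loss of water; the E/Z mixture and the racemic sulfoxide are of no consequence because both elements are destroyed in step 8.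

Step 8
Reactants: 14 1,2-bis(benzyloxy)-5-bromo-3-[2-(methanesulfinyl)-2-(methylsulfanyl)ethenyl]benzene
Product: 15 methyl 2-[2,3-bis(benzyloxy)-5-bromophenyl]acetate
Conditions: HCl (ca. 2 M, anhydrous) in MeOH, 25 °C to 50 °C
Reagents that add atoms: methanol, CO
Why: Acid alcoholysis of the ketene dithioacetal S-oxide (C-protonation, addition of methanol, Pummerer-type loss of dimethyl disulfide) gives the arylacetic ester; overall a one-carbon homologation in which the former formyl carbon becomes the benzylic CH2.

Step 9
Reactants: 10 6-[3,4-bis(benzyloxy)phenyl]-2-methyl-4-oxo-4H-pyran-3-carboxylic acid; 15 methyl 2-[2,3-bis(benzyloxy)-5-bromophenyl]acetate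
Product: 18 6-[2,3-bis(benzyloxy)-5-bromophenyl]-2-[3,4-bis(benzyloxy)phenyl]-5,7-dihydroxy-4H-chromen-4-one, via acid chloride 16 (not isolated), via beta-keto ester 17 (not isolated)
Conditions: 10, (COCl)2, DMF (cat.), CH2Cl2, 0 °C to 25 °C, evaporate; 15, LiN(SiMe3)2 (2.2 equiv), THF, −78 °C, then 16, −78 °C to 0 °C; then LiN(SiMe3)2 (1.3 equiv), 0 °C to 40 °C; aq. HCl
Reagents that add atoms: none
Why: The lithium enolate of 15 is acylated on carbon by 16 (crossed Claisen condensation) and the resulting 17 is at once deprotonated to its enolate; the second portion of base removes a proton from the 2-methyl group, a vinylogous methyl ketone, and the lateral carbanion (C8'') attacks the ester carbonyl (C7'') in a Dieckmann condensation, methoxide leaves and the cyclohexadienone tautomerises to the 5,7-dihydroxychromone dianion, an irreversible aromatisation that drives the sequence. The closest known reaction types are the Claisen-mode cyclisation of 3,5,7-triketo esters to acylphloroglucinols, which is also the ring-forming step of chalcone synthase in flavonoid biosynthesis, and the lateral-anion Claisen/Dieckmann annulation of o-toluate esters to naphthalene-1,3-diols. Ring A is closed in the 6-(enolexo)-exo-trig mode. No stereocentre is formed, since the sp3 centre C6'' of 17 is lost on aromatisation. The selectivity needed is regiochemical, aryl at C6'' and not at C8'', and it is secured by connectivity: O1''–C8a'' already exists in the pyranone and C8'' is its methyl carbon, so no symmetrical acylphloroglucinol can arise as long as the pyranone stays closed, which is why a non-nucleophilic amide base is used. Carbon acylation in the first stage is favoured by the combination of a lithium ester enolate and an acid chloride at −78 °C, and an enol lactone formed by oxygen attack in the second stage should revert under the basic conditions whereas the aromatic product cannot.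

Step 10
Reactants: 18 6-[2,3-bis(benzyloxy)-5-bromophenyl]-2-[3,4-bis(benzyloxy)phenyl]-5,7-dihydroxy-4H-chromen-4-one
Product: 19 7-(benzyloxy)-6-[2,3-bis(benzyloxy)-5-bromophenyl]-2-[3,4-bis(benzyloxy)phenyl]-5-hydroxy-4H-chromen-4-one
Conditions: BnBr (1.1 equiv), K2CO3 (1.2 equiv), acetone, 50 °C
Reagents that add atoms: benzyl bromide, BrCc1ccccc1
Why: Williamson etherification selective for the acidic, unchelated 7''-hydroxyl; the 5''-hydroxyl is held in a hydrogen bond to the C4'' carbonyl and is left free on purpose.

Step 11
Reactants: 19 7-(benzyloxy)-6-[2,3-bis(benzyloxy)-5-bromophenyl]-2-[3,4-bis(benzyloxy)phenyl]-5-hydroxy-4H-chromen-4-one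
Product: 20 7-(benzyloxy)-6-[2,3-bis(benzyloxy)-5-(4,4,5,5-tetramethyl-1,3,2-dioxaborolan-2-yl)phenyl]-2-[3,4-bis(benzyloxy)phenyl]-5-hydroxy-4H-chromen-4-one
Conditions: B2pin2 (1.3 equiv), Pd(dppf)Cl2 (5 mol%), KOAc (3 equiv), 1,4-dioxane, 90 °C
Reagents that add atoms: bis(pinacolato)diboron, CC1(C)OB(OC1(C)C)B1OC(C)(C)C(C)(C)O1
Why: Miyaura borylation (oxidative addition of the aryl bromide to zerovalent palladium, acetate-assisted transmetalation with the diboron reagent, reductive elimination); the C–Br carbon has two ortho hydrogens and is unhindered.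

Step 12
Reactants: 21 5,7-dihydroxy-4H-chromen-4-one
Product: 22 5,7-bis(benzyloxy)-4H-chromen-4-one
Conditions: BnBr (2.5 equiv), K2CO3 (3 equiv), DMF, 70 °C
Reagents that add atoms: benzyl bromide, BrCc1ccccc1
Why: Double Williamson etherification; the chelated 5-hydroxyl needs the higher temperature and the excess of halide.

Step 13
Reactants: 20 7-(benzyloxy)-6-[2,3-bis(benzyloxy)-5-(4,4,5,5-tetramethyl-1,3,2-dioxaborolan-2-yl)phenyl]-2-[3,4-bis(benzyloxy)phenyl]-5-hydroxy-4H-chromen-4-one; 22 5,7-bis(benzyloxy)-4H-chromen-4-one
Product: 23 (2S)-5,7-bis(benzyloxy)-2-{3,4-bis(benzyloxy)-5-[7-(benzyloxy)-2-[3,4-bis(benzyloxy)phenyl]-5-hydroxy-4-oxo-4H-chromen-6-yl]phenyl}-2,3-dihydro-4H-chromen-4-one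
Conditions: 22 (1.5 equiv), [Rh(OH)(cod)]2 (3 mol%), (S)-MeO-F12-BIPHEP [(S)-2,2'-bis[bis(3,4,5-trifluorophenyl)phosphino]-6,6'-dimethoxy-1,1'-biphenyl] (6.6 mol%), K3PO4 (0.5 equiv), toluene/H2O (10:1), 40 °C
Reagents that add atoms: none
Why: Rhodium-catalysed asymmetric 1,4-addition of an arylboron reagent to an enone (Hayashi–Miyaura reaction): transmetalation to an aryl–rhodium species, enantioface-selective insertion of the chromone C2=C3 bond and protonolysis by water. C2 is set by the chiral bisphosphine, which should deliver the aryl group to the Re face of C2 (2S) by analogy with the (S)-BINAP family, which gives (S)-3-arylcyclohexanones with the same facial sense; the ligand antipode is available should a model addition show the opposite sense. The flavone enone of 20 is beta,beta-disubstituted and should not insert.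

Step 14
Reactants: 23 (2S)-5,7-bis(benzyloxy)-2-{3,4-bis(benzyloxy)-5-[7-(benzyloxy)-2-[3,4-bis(benzyloxy)phenyl]-5-hydroxy-4-oxo-4H-chromen-6-yl]phenyl}-2,3-dihydro-4H-chromen-4-one
Product: 24 (2S)-2-{5-[2-(3,4-dihydroxyphenyl)-5,7-dihydroxy-4-oxo-4H-chromen-6-yl]-3,4-dihydroxyphenyl}-5,7-dihydroxy-2,3-dihydro-4H-chromen-4-one (target)
Conditions: H2 (1 atm), 10% Pd/C, THF/MeOH (1:1), 25 °C; filtration and isolation under argon
Reagents that add atoms: none
Why: Hydrogenolysis of seven aryl benzyl ethers on palladium under neutral conditions, so that C2 is not epimerised by ring opening; aryl benzyl ethers should cleave faster than the flavone double bond is reduced or the benzylic C2–O1 bond is hydrogenolysed, and the reaction is stopped at full debenzylation.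

## Compound list

1 | tert-butyl acetoacetate | CC(=O)CC(=O)OC(C)(C)C | starting material
2 | pyrrolidine | C1CCNC1 | starting material
3 | tert-butyl (2E)-3-(pyrrolidin-1-yl)but-2-enoate | C/C(N1CCCC1)=C\C(=O)OC(C)(C)C | intermediate
4 | 3,4-bis(benzyloxy)benzoic acid | OC(=O)c1ccc(OCc2ccccc2)c(OCc2ccccc2)c1 | starting material
5 | Meldrum's acid (2,2-dimethyl-1,3-dioxane-4,6-dione) | CC1(C)OC(=O)CC(=O)O1 | starting material
6 | 5-{[3,4-bis(benzyloxy)phenyl](hydroxy)methylidene}-2,2-dimethyl-1,3-dioxane-4,6-dione | CC1(C)OC(=O)C(=C(O)c2ccc(OCc3ccccc3)c(OCc3ccccc3)c2)C(=O)O1 | intermediate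
7 | 3-[3,4-bis(benzyloxy)phenyl]prop-1-ene-1,3-dione (aroylketene) | O=C=CC(=O)c1ccc(OCc2ccccc2)c(OCc2ccccc2)c1 | intermediate
8 | tert-butyl 2-{3-[3,4-bis(benzyloxy)phenyl]-3-oxopropanoyl}-3-(pyrrolidin-1-yl)but-2-enoate | CC(N1CCCC1)=C(C(=O)OC(C)(C)C)C(=O)CC(=O)c1ccc(OCc2ccccc2)c(OCc2ccccc2)c1 | intermediate
9 | tert-butyl 6-[3,4-bis(benzyloxy)phenyl]-2-methyl-4-oxo-4H-pyran-3-carboxylate | Cc1oc(-c2ccc(OCc3ccccc3)c(OCc3ccccc3)c2)cc(=O)c1C(=O)OC(C)(C)C | intermediate
10 | 6-[3,4-bis(benzyloxy)phenyl]-2-methyl-4-oxo-4H-pyran-3-carboxylic acid | Cc1oc(-c2ccc(OCc3ccccc3)c(OCc3ccccc3)c2)cc(=O)c1C(=O)O | intermediate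
11 | 5-bromo-2-hydroxy-3-methoxybenzaldehyde | COc1cc(Br)cc(C=O)c1O | starting material
12 | 5-bromo-2,3-dihydroxybenzaldehyde | O=Cc1cc(Br)cc(O)c1O | intermediate
13 | 2,3-bis(benzyloxy)-5-bromobenzaldehyde | O=Cc1cc(Br)cc(OCc2ccccc2)c1OCc1ccccc1 | intermediate
14 | 1,2-bis(benzyloxy)-5-bromo-3-[2-(methanesulfinyl)-2-(methylsulfanyl)ethenyl]benzene | CS(=O)C(SC)=Cc1cc(Br)cc(OCc2ccccc2)c1OCc1ccccc1 | intermediate
15 | methyl 2-[2,3-bis(benzyloxy)-5-bromophenyl]acetate | COC(=O)Cc1cc(Br)cc(OCc2ccccc2)c1OCc1ccccc1 | intermediate
16 | 6-[3,4-bis(benzyloxy)phenyl]-2-methyl-4-oxo-4H-pyran-3-carbonyl chloride | Cc1oc(-c2ccc(OCc3ccccc3)c(OCc3ccccc3)c2)cc(=O)c1C(Cl)=O | intermediate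
17 | methyl 2-[2,3-bis(benzyloxy)-5-bromophenyl]-3-{6-[3,4-bis(benzyloxy)phenyl]-2-methyl-4-oxo-4H-pyran-3-yl}-3-oxopropanoate | COC(=O)C(c1cc(Br)cc(OCc2ccccc2)c1OCc1ccccc1)C(=O)c1c(C)oc(-c2ccc(OCc3ccccc3)c(OCc3ccccc3)c2)cc1=O | intermediate
18 | 6-[2,3-bis(benzyloxy)-5-bromophenyl]-2-[3,4-bis(benzyloxy)phenyl]-5,7-dihydroxy-4H-chromen-4-one | O=c1cc(-c2ccc(OCc3ccccc3)c(OCc3ccccc3)c2)oc2cc(O)c(-c3cc(Br)cc(OCc4ccccc4)c3OCc3ccccc3)c(O)c12 | intermediate
19 | 7-(benzyloxy)-6-[2,3-bis(benzyloxy)-5-bromophenyl]-2-[3,4-bis(benzyloxy)phenyl]-5-hydroxy-4H-chromen-4-one | O=c1cc(-c2ccc(OCc3ccccc3)c(OCc3ccccc3)c2)oc2cc(OCc3ccccc3)c(-c3cc(Br)cc(OCc4ccccc4)c3OCc3ccccc3)c(O)c12 | intermediate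
20 | 7-(benzyloxy)-6-[2,3-bis(benzyloxy)-5-(4,4,5,5-tetramethyl-1,3,2-dioxaborolan-2-yl)phenyl]-2-[3,4-bis(benzyloxy)phenyl]-5-hydroxy-4H-chromen-4-one | O=c1cc(-c2ccc(OCc3ccccc3)c(OCc3ccccc3)c2)oc2cc(OCc3ccccc3)c(-c3cc(B4OC(C)(C)C(C)(C)O4)cc(OCc4ccccc4)c3OCc3ccccc3)c(O)c12 | intermediate
21 | 5,7-dihydroxy-4H-chromen-4-one | O=c1ccoc2cc(O)cc(O)c12 | starting material
22 | 5,7-bis(benzyloxy)-4H-chromen-4-one | O=c1ccoc2cc(OCc3ccccc3)cc(OCc3ccccc3)c12 | intermediate
23 | (2S)-5,7-bis(benzyloxy)-2-{3,4-bis(benzyloxy)-5-[7-(benzyloxy)-2-[3,4-bis(benzyloxy)phenyl]-5-hydroxy-4-oxo-4H-chromen-6-yl]phenyl}-2,3-dihydro-4H-chromen-4-one | O=C1C[C@@H](c2cc(OCc3ccccc3)c(OCc3ccccc3)c(-c3c(OCc4ccccc4)cc4oc(-c5ccc(OCc6ccccc6)c(OCc6ccccc6)c5)cc(=O)c4c3O)c2)Oc2cc(OCc3ccccc3)cc(OCc3ccccc3)c21 | intermediate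
24 | (2S)-2-{5-[2-(3,4-dihydroxyphenyl)-5,7-dihydroxy-4-oxo-4H-chromen-6-yl]-3,4-dihydroxyphenyl}-5,7-dihydroxy-2,3-dihydro-4H-chromen-4-one | O=C1C[C@@H](c2cc(O)c(O)c(-c3c(O)cc4oc(-c5ccc(O)c(O)c5)cc(=O)c4c3O)c2)Oc2cc(O)cc(O)c21 | target

## Step count and least certain steps

Total step count: 14. Longest linear sequence: 9 steps (steps 5, 6, 7, 8, 9, 10, 11, 13, 14, from 11).

Step 9 (key step). The second stage is the most likely point of failure. Ring closure must occur on an ester carbonyl that is part of a beta-keto ester enolate, is flanked by an ortho-substituted aryl group and, in the lithium-chelated enolate geometry, points away from C8''. If closure is slow, prolonged exposure to methoxide and amide can open the pyranone; the ring-opened triketide would reclose through a symmetrical acylphloroglucinol and the C6''/C8'' control would be lost. Retro-Claisen cleavage of the keto ester is a second slow-closure risk, and oxygen acylation in the first stage is the lesser one. The fallback reverses the order of the two C–C bonds (an o-toluate-type annulation); it sets out from 10 and 15 and returns at 18. 10 is esterified (CH3I, K2CO3, DMF) to methyl 6-[3,4-bis(benzyloxy)phenyl]-2-methyl-4-oxo-4H-pyran-3-carboxylate F1. 15 is saponified (LiOH, THF/H2O) to 2-[2,3-bis(benzyloxy)-5-bromophenyl]acetic acid F2, which is activated with 1,1'-carbonyldiimidazole to the acyl imidazole F3. The lateral lithium dienolate of F1 (LiN(SiMe3)2, THF, −78 °C; two equivalents, because the product is more acidic) is acylated at its methylene carbon by F3 to give the ketone F4, in which C7''–C8'' is in place. KOC(CH3)3 or NaH in THF then closes ring A by Dieckmann attack of the benzylic ketone enolate (C6'') on the ring ester (C5''). The hindered bond is now formed intramolecularly and on a neutral ester, as in the cyclisation of 2-(2-oxoalkyl)benzoates to naphthalene-1,3-diols.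

Step 3. Proton transfer from the strongly acidic 6 to the enamine can park both partners as a salt, so that ketene 7 forms slowly and dimerises or is captured on oxygen; incomplete loss of pyrrolidine from 8 is a second possibility. The fallback is an ynone cycloisomerisation that sets out from 1 and returns at 9. Commercial 3,4-bis(benzyloxy)benzaldehyde is converted by the Corey–Fuchs reaction (CBr4, PPh3) into the dibromoalkene F5 and then (n-C4H9Li, then CO2) into 3-[3,4-bis(benzyloxy)phenyl]prop-2-ynoic acid F6. Its acid chloride F7 ((COCl)2, DMF cat.) acylates the magnesium enolate of 1 (MgCl2, pyridine, CH2Cl2) on carbon to give the ynone F8. The acetyl enol oxygen of F8 then adds to the ynone in the 6-endo-dig mode (Et3N or TsOH) to give 9.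

Step 13. Protodeboronation of the electron-rich, valuable 20 may outrun insertion into 22, which is a deactivated 5,7-dialkoxy acceptor. The aqueous base may also reopen the product by retro-oxa-Michael reaction and erode the configuration, and the large aryl group may weaken facial discrimination. The fallback replaces asymmetric catalysis by resolution; it sets out from 20 and 22 and returns at 23. The addition is run with an achiral catalyst ([Rh(OH)(cod)]2 with racemic BINAP, same solvent and base) to give the racemate F9, and the enantiomers are separated by preparative HPLC on a chiral stationary phase; the 2S enantiomer is 23.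

Step 14. Over-reduction may set in before the seventh benzyl group is gone (saturation of C2''=C3'', hydrogenolysis of the benzylic C2–O1 bond, reduction of the C4 ketone), and the two catechols may oxidise in air during isolation. The fallback is a non-reductive debenzylation that goes from 23 directly to 24 and makes no new compound (F0): BCl3 with pentamethylbenzene as benzyl cation scavenger, CH2Cl2, −78 °C, quenched cold with methanol so that the flavanone is not exposed to acid at higher temperature.

## Further compounds

F1 | step 9 | methyl 6-[3,4-bis(benzyloxy)phenyl]-2-methyl-4-oxo-4H-pyran-3-carboxylate | COC(=O)c1c(C)oc(-c2ccc(OCc3ccccc3)c(OCc3ccccc3)c2)cc1=O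
F2 | step 9 | 2-[2,3-bis(benzyloxy)-5-bromophenyl]acetic acid | OC(=O)Cc1cc(Br)cc(OCc2ccccc2)c1OCc1ccccc1
F3 | step 9 | 2-[2,3-bis(benzyloxy)-5-bromophenyl]-1-(1H-imidazol-1-yl)ethan-1-one | O=C(Cc1cc(Br)cc(OCc2ccccc2)c1OCc1ccccc1)n1ccnc1
F4 | step 9 | methyl 2-{3-[2,3-bis(benzyloxy)-5-bromophenyl]-2-oxopropyl}-6-[3,4-bis(benzyloxy)phenyl]-4-oxo-4H-pyran-3-carboxylate | COC(=O)c1c(CC(=O)Cc2cc(Br)cc(OCc3ccccc3)c2OCc2ccccc2)oc(-c2ccc(OCc3ccccc3)c(OCc3ccccc3)c2)cc1=O
F5 | step 3 | 1,2-bis(benzyloxy)-4-(2,2-dibromoethenyl)benzene | BrC(Br)=Cc1ccc(OCc2ccccc2)c(OCc2ccccc2)c1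
F6 | step 3 | 3-[3,4-bis(benzyloxy)phenyl]prop-2-ynoic acid | OC(=O)C#Cc1ccc(OCc2ccccc2)c(OCc2ccccc2)c1
F7 | step 3 | 3-[3,4-bis(benzyloxy)phenyl]prop-2-ynoyl chloride | O=C(Cl)C#Cc1ccc(OCc2ccccc2)c(OCc2ccccc2)c1
F8 | step 3 | tert-butyl 2-acetyl-5-[3,4-bis(benzyloxy)phenyl]-3-oxopent-4-ynoate | CC(=O)C(C(=O)OC(C)(C)C)C(=O)C#Cc1ccc(OCc2ccccc2)c(OCc2ccccc2)c1
F9 | step 13 | racemic 5,7-bis(benzyloxy)-2-{3,4-bis(benzyloxy)-5-[7-(benzyloxy)-2-[3,4-bis(benzyloxy)phenyl]-5-hydroxy-4-oxo-4H-chromen-6-yl]phenyl}-2,3-dihydro-4H-chromen-4-one | O=C1CC(c2cc(OCc3ccccc3)c(OCc3ccccc3)c(-c3c(OCc4ccccc4)cc4oc(-c5ccc(OCc6ccccc6)c(OCc6ccccc6)c5)cc(=O)c4c3O)c2)Oc2cc(OCc3ccccc3)cc(OCc3ccccc3)c21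
F0 | step 14 | none | none
A1 | alternative 1 | 7-(benzyloxy)-2-[3,4-bis(benzyloxy)phenyl]-5-hydroxy-4H-chromen-4-one (7,3',4'-tri-O-benzylluteolin) | O=c1cc(-c2ccc(OCc3ccccc3)c(OCc3ccccc3)c2)oc2cc(OCc3ccccc3)cc(O)c12
A2 | alternative 1 | 7-(benzyloxy)-2-[3,4-bis(benzyloxy)phenyl]-5-hydroxy-6-iodo-4H-chromen-4-one | O=c1cc(-c2ccc(OCc3ccccc3)c(OCc3ccccc3)c2)oc2cc(OCc3ccccc3)c(I)c(O)c12
A3 | alternative 1 | 3,4-bis(benzyloxy)-5-(4,4,5,5-tetramethyl-1,3,2-dioxaborolan-2-yl)benzaldehyde | O=Cc1cc(OCc2ccccc2)c(OCc2ccccc2)c(B2OC(C)(C)C(C)(C)O2)c1
A4 | alternative 1 | 3,4-bis(benzyloxy)-5-[7-(benzyloxy)-2-[3,4-bis(benzyloxy)phenyl]-5-hydroxy-4-oxo-4H-chromen-6-yl]benzaldehyde | O=Cc1cc(OCc2ccccc2)c(OCc2ccccc2)c(-c2c(OCc3ccccc3)cc3oc(-c4ccc(OCc5ccccc5)c(OCc5ccccc5)c4)cc(=O)c3c2O)c1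
A5 | alternative 2 | 3-(benzyloxy)-4-[({7-(benzyloxy)-2-[3,4-bis(benzyloxy)phenyl]-4-oxo-4H-chromen-5-yl}oxy)methoxy]-5-bromobenzaldehyde | O=Cc1cc(Br)c(OCOc2cc(OCc3ccccc3)cc3oc(-c4ccc(OCc5ccccc5)c(OCc5ccccc5)c4)cc(=O)c23)c(OCc2ccccc2)c1
A6 | alternative 2 | methylene-bridged (O4'–CH2–O5'') dibenzodioxepine formed from A5 by C5'–C6'' ring closure | O=Cc1cc2c(OCOc3c-2c(OCc4ccccc4)cc4oc(-c5ccc(OCc6ccccc6)c(OCc6ccccc6)c5)cc(=O)c34)c(OCc2ccccc2)c1
A7 | alternative 3 | (2S)-5,7-bis(benzyloxy)-2-(3,4-dihydroxyphenyl)-2,3-dihydro-4H-chromen-4-one | O=C1C[C@@H](c2ccc(O)c(O)c2)Oc2cc(OCc3ccccc3)cc(OCc3ccccc3)c21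
A8 | alternative 3 | 4-[(2S)-5,7-bis(benzyloxy)-4-oxo-3,4-dihydro-2H-chromen-2-yl]cyclohexa-3,5-diene-1,2-dione | O=C1C[C@@H](C2=CC(=O)C(=O)C=C2)Oc2cc(OCc3ccccc3)cc(OCc3ccccc3)c21
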